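**The share.** The ratio of target formed to starting material used, read at the end of the noon run, is 80.9%; I call it the share, a selectivity as read from that run. The last winter reading gives 80.4% at 35 °C, and with a scatter of 1 percentage point on each reading I see no trend with temperature. Each step takes one partner per starting material, so the share times the smaller charge, over the charge of starting material, gives what I take as a ceiling for target, an estimate that stands on the share as read. Idle adduct is counted as target.

| setting | midnight | noon | winter | theta | zeta | eta | beta | alpha | gamma |
|---|---|---|---|---|---|---|---|---|---|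
| starting material | 0.30 M | 0.30 M | 0.17 M | 0.30 M | 0.30 M | 0.20 M | 0.10 M | 0.30 M | 0.30 M |
| partner | 0.13 M | 1.9 M | 0.39 M | 0.120 M | 0.120 M | 0.100 M | 1.50 M | 0.390 M | 0.200 M |
| temperature | 35 °C | 75 °C | 35 °C | 70 °C | 40 °C | 110 °C | 70 °C | 70 °C | 70 °C |
| remark | run made earlier | run made earlier | run made earlier |  |  |  |  |  |  |
| time |  |  |  | 1.0 h | 1.0 h | 1.0 h | 1.0 h | 1.0 h | 1.0 h |

midnight run (percent of the starting material charged)

| time / h | target / % | starting material / % |
|---|---|---|
| 0.500 | 0.2 | 98.3 |
| 1.33 | 5.0 | 94.5 |
| 2.50 | 4.8 | 94.1 |
| 4.00 | 9.8 | 88.4 |

noon run (percent of the starting material charged)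

| time / min | target / % | starting material / % |
|---|---|---|
| 10.0 | 62.0 | 24.4 |
| 20.0 | 74.2 | 7.4 |
| 30.0 | 77.2 | 3.4 |
| 40.0 | 79.7 | 1.5 |

winter run (percent of the starting material charged)

| time / h | target / % | starting material / % |
|---|---|---|
| 1.00 | 8.5 | 92.2 |
| 2.00 | 13.7 | 82.4 |
| 3.00 | 20.8 | 76.5 |
| 4.00 | 25.1 | 68.8 |

(standard deviation of a reading: 1 percentage point)

- amounts and yields of target count idle adduct too
- what was read earlier has a scatter of 1 percentage point, one standard deviation
- steps thought possible: starting material + partner -> target; starting material + partner -> isomer of the product; partner + target <-> idle adduct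

* the flasks by amount of target, in percent of the starting material charged, highest first, at 1.0 h (theta / zeta / eta / beta / alpha / gamma)
* the same order at 8.0 h (theta / zeta / eta / beta / alpha / gamma)
* the amount of target, in percent of the starting material charged of the flask you put first, at 1.0 h
* the amount of target, in percent of the starting material charged of the flask you put last, at 1.0 h

**First instants.** In theta, [starting material] is 0.30 M and [partner] is 0.120 M, so partner is the limiting reagent. Both steps start together, and the share divides their output.

**The middle.** In theta starting material stands in excess by a factor of 2.50, so I treat partner roughly as a pseudo-first-order reactant. Noon's first reading, with [partner] taken as charged, gives theta a partner lifetime of 0.748 h; that is reckoned at noon's 75 °C, hotter than theta's 70 °C, so I expect theta's to be somewhat longer. So 1.0 h is 1.34 lifetimes, and I expect theta to be well under its ceiling then.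

**The end.** By 8.0 h, about ten times that lifetime, theta should approach its ceiling of 32.4%. Gamma's ceiling is 53.9% and eta's is 40.5%. Eta, at 110 °C, hotter than gamma's 70 °C, should arrive early, but gamma's ceiling is higher, so I rank gamma above eta at 8.0 h.

**The forecast.** It gives beta > alpha > eta > gamma > theta > zeta at 1.0 h and beta > alpha > gamma > eta > theta > zeta at 8.0 h, with 80% on top and 3.5% at the bottom. Its ground for the yields is “Selectivity to target is about 0.81 throughout”, and it holds eta at 40 at both times.

**The flasks.** They stand beta > alpha > eta > gamma > theta > zeta at 1.0 h and beta > alpha > gamma > eta > theta > zeta at 8.0 h, with beta at 78.9% and zeta at 3.52%.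

    starting material + partner → target (k = 8.17 × 10⁻⁴ L mol⁻¹ s⁻¹, Ea = 66.0 kJ mol⁻¹)
    starting material + partner → isomer of the product (k = 2.12 × 10⁻⁴ L mol⁻¹ s⁻¹, Ea = 73.0 kJ mol⁻¹)
    partner + target ⇌ idle adduct, settled at all times (K = 5.00 L mol⁻¹, ΔH = 17.0 kJ mol⁻¹)
    (constants at 70 °C)

Zeta moved to 65 °C gives 15.1% at 1.00 h, still below theta's 18.2%. Theta's two steps run while its partner falls to 0.331% of its charge at 10.0 h, when target stands at 31.6% against the ceiling of 32.4%. Eta's steps run while its partner falls to 7.11% of its charge at 0.500 h and 0% at 10.0 h, when target stands at 37.4% under its ceiling of 40.5% and isomer of the product at 12.6%, a share of 74.8%.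

The earlier runs and the new flask are simulated with constants of no real substance; noise was put on by code.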